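Convention and assumption: daucane numbering is used for every intermediate. C1 is the quaternary fusion carbon with the methyl group, C2 and C3 are ring CH2, C4 is the isopropyl carbinol carbon, C5 is the fusion CH, and C6 is the veratrate carbon. C7 is CH2, C8 is the methyl-bearing alkene carbon, C9 is the alkene CH, and C10 is the angelate carbon. β is the face of the C1 methyl group and α is the opposite face. β-Dicarbonyl compounds are drawn as one tautomer. Stereocentres that are erased later are left open in the SMILES strings.

## Analysis of the target

The target is a daucane diester: a cyclopentane (C1–C5) trans-fused along C1–C5 to a cycloheptene (C1, C5–C10) whose only ring alkene is the trisubstituted C8=C9. It has five stereocentres, (1S,4R,5S,6S,10R). The C1 methyl and the C4 hydroxyl lie on the β face, whereas H5, the isopropyl group and both acyloxy groups lie on the α face. As a result the C6 oxygen is equatorial and the C10 oxygen is pseudoaxial, anti to the neighbouring methyl group.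

Three groups are sensitive:
- The (Z)-angelate slips to the tiglate under nucleophilic catalysis.
- The allylic C10 ester can ionise, or leave by vinylogous elimination whenever C6 is a ketone.
- The tertiary C4 alcohol is the hydroxyl of an aldol as long as C6 is a carbonyl.

The hard points are these:
- The seven-membered ring sits next to a quaternary carbon.
- The ring fusion is trans.
- C6 and C10 must be told apart.
- The alkene must be placed on the C10 side.
- The C10 oxygen sits on the face from which reagents normally attack, so hydride has to come from the methyl side.

The strategy rests on the chain C6–C7–C8–C9–C10. With both oxygenated carbons raised to ketones it is a 1,5-diketone, the pattern left by a [2+2] photocycloaddition followed by retro-aldol cleavage. Excising C8–C9 contracts the seven-membered ring to a cyclopentane-1,3-dione (C7 bonded to C10) fused to the cyclopentane that already holds C1. The methyl-bearing alkene carbon C8 then reads as an isomerised exocyclic methylene, which points to allene as the two-carbon unit.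

## Retrosynthetic reasoning

**Acyl–oxygen bonds at C10 and C6.** Target 26 is cut first at the angelate, giving alcohol 23 and angelic acid 24 (activated as mixed anhydride 25). It is then cut at the veratrate, giving triol 21 and acid chloride 22. The angelate goes on last because it is the most fragile group, and because at that stage no ketone is left that could trigger vinylogous loss of a C10 ester. The forward acylation of 21 has to choose the equatorial C6 hydroxyl over the pseudoaxial, neopentyl C10 hydroxyl and the tertiary C4 hydroxyl.

**C6–H bond.** Triol 21 goes back to ketol 20. The cut is made here because the 4β-hydroxyl of 20 can carry a hydride to the β face of C6. This gives the 6α-alcohol and leaves everything else alone. An undirected hydride would come from the α face, away from the methyl group, and give the wrong epimer.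

**C4–isopropyl and C5–H bonds.** Ketol 20 goes back through carbinol 19 to enone 17 and Grignard reagent 18. An isopropyl metal cannot be added to a free C4/C6 β-diketone, which would only be deprotonated. Nor can it be added to a cis-fused C4 ketone, which would be attacked from the convex β face. C6 is therefore masked as an enol ether. C5 is then sp2, the fusion problem is suspended, and the C1 methyl is the only bias at C4. The mask is a silyl group, because acid hydrolysis of an alkyl enol ether would ionise the tertiary allylic carbinol. The C5–H bond is made when the enol is released. It is not left to a later base equilibration, since any base would first move the β,γ-alkene of 20 into conjugation with C6.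

**C10–H bond.** Alcohol 17 goes back to enone 16. C10 must be at the alcohol level before 18 is used, and the vinylogous ester of 16 is the one platform on which C10 is the only reactive carbonyl. Substrate control would deliver hydride anti to the methyl group, so the forward step needs a chiral reagent that reads the two flanks of the carbonyl.

**Functional-group changes back to the ring-expansion product.** Enone 16 comes from enolised trione 15 by O-silylation. Trione 15 comes from its exocyclic isomer 14 by alkene migration, and 14 comes from ketal 13 by hydrolysis. The order matters. In 13 the methylene is flanked by two equivalent ketones and could move either way. In 14 the C4/C6 β-diketone is present as its enolate under base, so only C10 still acidifies its neighbour, and the alkene goes to C8=C9.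

**Key disconnection: C7–C8 and C9–C10 cut, C7–C10 restored.** Dione 13 goes back through methylenecyclobutanol 12 to bicyclic 1,3-dione 10 and allene 11. This removes the seven-membered ring, the hardest ring to close next to C1, and replaces it by a five-membered ring made by a condensation. Allene brings C8, C9 and the future methyl carbon at the right oxidation level. The forward reaction needs the central allene carbon on the dione CH2.

**C7–C10 bond.** Dione 10 goes back to keto ester 9 by an intramolecular Claisen condensation. The bond chosen is the one that the key step breaks again, so its only role is to build the chromophore. The cis fusion is enforced by ring strain, and C5 needs no control beforehand.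

**Functional-group changes.** Ester 9 comes from vinyl ketone 8 (vinyl to methyl ester). Ketone 8 comes from alcohol 7 by oxidation, and 7 comes from aldol 5 by ketalisation at C4 through silyl ether 6. The ketal keeps C4 out of the Claisen step and out of the chromophore.

**C1–C10 and C5–C6 bonds.** Aldol 5 goes back through enolate 4 to enone 1, vinyl Grignard reagent 2 and acetaldehyde 3. Conjugate addition creates quaternary C1 under catalyst control. Trapping the enolate where it is formed is the only simple way to functionalise hindered C5 rather than C3.

## Alternatives that were turned down

**Alternative 1: Ireland–Claisen ring contraction.** The cut is C1–C10, with the cyclopentane left open. In the forward sense the silyl ketene acetal of seven-membered lactone A1, whose ring oxygen sits on the tertiary allylic carbon C8, rearranges through a boat transition state to cycloheptene acid A2. C1–C10 forms, O–C8 breaks, and the former lactone carbonyl ends as a carboxyl group (C2) on quaternary C1.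

In its favour:
- The alkene is born at C8=C9.
- C6 and C10 arrive as differently protected alcohols.
- C1 and C10 are set together by chirality transfer.

On these three points it is stronger than the chosen route, which must move an alkene, tell two ketones apart and reduce both.

Against it:
- A1 already needs C5, C6, the tertiary C8 carbinol and a defined enol-ether geometry, all made before any ring helps.
- Its α-branched position next to the bulky C5 side chain is hard to enolise.
- After A2 the cyclopentane is still missing. C3 has to be attached to a neopentyl carboxyl group, and the ring must be closed onto C4 while the tertiary alcohol is created stereoselectively.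

The chosen strategy offers instead a catalytic entry to C1 in the first step and both rings after six steps.

**Alternative 2: intramolecular oxyallyl (4+3) cycloaddition.** The cuts are C1–C5 and C8–C9. The oxyallyl cation from tertiary α-chloro methyl ketone A3 adds across its tethered 2-silyloxydiene and closes both rings at once to give A4. This is the most convergent plan: two rings and two bonds arise from an open chain, and the C4 carbinol is in place from the start. The whole C4 problem of the chosen route therefore disappears, and on that point it is clearly stronger.

Against it:
- An acyclic silyloxydiene must reach the s-cis form.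
- It can also react as a simple silyl enol ether, giving stepwise alkylation, (3+2) closure or a Favorskii pathway.
- C1 and C5 would be controlled only by a remote acyclic carbinol, so the trans fusion is not secured.
- The enantiopure tertiary carbinol of A3 needs its own asymmetric synthesis.
- A4 has C8 saturated and the alkene at C6=C7 as an enol ether, so C8=C9 still has to be introduced by dehydrogenation from C10.

The chosen strategy places its risk in a ring expansion on a rigid bicycle whose stereocentres are spectators.

**Alternative 3: enone–enediol ether photocycloaddition, then glycol cleavage.** The cuts are C1–C10 and C5–C6. Enone A5 adds photochemically to bis(silyloxy)cyclopentene A6 to give the 5-4-5 tricycle A7. Desilylation and cleavage of the C6–C10 glycol then give saturated trione A8. It is the shortest way to the carbon skeleton, uses a well-known variant of the same photochemical logic, and needs no allene. In step count up to the bicycle it beats the chosen route.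

Against it:
- Quaternary C1 is created in the photoreaction of an achiral enone, so the material is racemic and a resolution is unavoidable.
- The cycloaddition must join a β-substituted enone carbon to a tetrasubstituted alkene, so two fully substituted carbons become neighbours.
- A8 lacks the alkene, so C8=C9 must be installed later.
- A8 still carries the C4/C6 β-diketone and the C6/C10 problem.

The chosen strategy fixes C1 by catalysis before the photochemistry and brings the unsaturation in with the two-carbon unit.

Key step: step 6

## Route

Step 1
Reactants: 1 3-methylcyclopent-2-en-1-one; 2 vinylmagnesium bromide; 3 acetaldehyde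
Product: 5 (3R)-2-(1-hydroxyethyl)-3-methyl-3-vinylcyclopentan-1-one (C1 defined; epimers at C5 and C6), via magnesium enolate 4 (not isolated)
Conditions: Cu(OTf)2 (3 mol %), chiral hydroxyalkyl-imidazolinium salt (NHC precursor, 4 mol %, the enantiomer that gives the C1 configuration drawn), 2, Et2O, −30 °C; then 3, −78 °C; aq. NH4Cl
Reagents that add atoms: none
Why: Copper-catalysed asymmetric conjugate addition of a Grignard reagent to a β-substituted cyclic enone, followed by aldol trapping of the regiodefined enolate 4; the chiral NHC–copper complex chooses the enone face and so sets quaternary C1. C5 and C6 arise as epimer mixtures, which is harmless because C6 becomes a carbonyl in step 3 and C5 stays adjustable until step 11.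

Step 2
Reactants: 5 aldol
Product: 7 hydroxy ketal (C4 ethylene ketal of 5), via O-trimethylsilyl ketal 6 (not isolated)
Conditions: (TMSOCH2)2 (2.5 equiv), TMSOTf (5 mol %), CH2Cl2, −78 → −20 °C; pyridine; then K2CO3 (cat.), MeOH, 0 °C
Reagents that add atoms: 1,2-bis(trimethylsilyloxy)ethane, C[Si](C)(C)OCCO[Si](C)(C)C
Why: Noyori ketalisation under aprotic, cold conditions, chosen because hot protic acid would dehydrate or cleave the aldol. The hydroxyl is silylated in passing (6) and freed again by methanolysis.

Step 3
Reactants: 7 hydroxy ketal
Product: 8 methyl ketone (C5 acetyl, C4 ketal, C1 vinyl)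
Conditions: Dess–Martin periodinane, NaHCO3, CH2Cl2, 0 °C → rt
Reagents that add atoms: none
Why: Dess–Martin oxidation of a secondary alcohol; the buffered neutral medium spares the ketal and the vinyl group. The C6 stereocentre is erased.

Step 4
Reactants: 8 methyl ketone
Product: 9 keto ester (C10 as methyl ester on C1, C5 acetyl, C4 ketal)
Conditions: O3, NaOH (2.5 M in MeOH), CH2Cl2, −78 °C
Reagents that add atoms: ozone, [O-][O+]=O; methanol, CO
Why: Ozonolysis in basic methanol: the aldehyde released from the vinyl group is trapped as its hemiacetal and oxidised by ozone to the methyl ester in the same flask. No other alkene is present, and at −78 °C the ketone is not enolised.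

Step 5
Reactants: 9 keto ester
Product: 10 cis-fused bicyclo[3.3.0]octane-2,4-dione (C6 and C10 carbonyls, C7 CH2, 1β-methyl, 5β-H, C4 ethylene ketal)
Conditions: KOtBu (2.2 equiv), THF, 0 °C → rt; cold 1 M HCl to pH 4
Reagents that add atoms: none
Why: Intramolecular Claisen (Dieckmann-type) condensation of a γ-keto ester, a 5-exo-trig attack of the C7 enolate on the C10 ester. C5 equilibrates under the base and only the cis isomer can close, so the cis fusion is enforced. The product is withdrawn as its stabilised enolate, which drives the reaction and keeps C5 from being deprotonated, so the ketal is not lost by β-elimination.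

Step 6
Reactants: 10 bicyclic 1,3-dione; 11 propa-1,2-diene (allene)
Product: 13 cis-fused 8-methylene-bicyclo[5.3.0]decane-6,10-dione with C4 ethylene ketal (1β-methyl, 5β-H), via methylenecyclobutanol 12 (not isolated)
Conditions: 11 (excess, condensed in), MeCN/CH2Cl2, −40 °C, hν (medium-pressure Hg lamp, Pyrex filter, λ > 290 nm), stopped short of full conversion; then rt in the dark
Reagents that add atoms: none
Why: Proposed new method: the enol of 10 (either tautomer) is a β-hydroxy enone chromophore whose triplet adds stepwise to one C=C of allene through a 1,4-biradical, closing the four-membered ring of methylenecyclobutanol 12 by radical recombination. 12 is a strained β-hydroxy ketone and opens by retro-aldol cleavage of the bond shared by the four- and five-membered rings (C7–C10), so the seven-membered ring arises by two-carbon expansion of the dione ring and not by an end-to-end cyclisation. The closest known reaction types are the de Mayo reaction of cyclic 1,3-dione enols with simple alkenes and the photocycloaddition of allene to cyclic enones; their combination is not established. The step needs head-to-head orientation, with the central allene carbon on the α-carbon of the chromophore (the dione CH2), which is the usual orientation of allene with cyclic enones and puts the methylene on C8. With that orientation both enol tautomers converge on 13: through the C10 enol the new bonds are C7–C8 and C9–C10, through the C6 enol they are C8–C9 and C6–C7, so the tautomer ratio does not matter. No stereocentre of 13 is new: the two centres of 12, set by approach of allene to the convex β face of the cis-bicyclooctane, revert to CH2 and C=O, and C1 and C5 are not touched. The ketal keeps C4 out of the chromophore, and the Pyrex filter, low temperature and incomplete conversion limit secondary photoreactions of the β,γ-unsaturated ketone units of 13.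

Step 7
Reactants: 13 ketal dione
Product: 14 8-methylene-4,6,10-trione, present as the hydrogen-bonded enol of the C4/C6 β-diketone (C5 sp2)
Conditions: 1 M HCl, THF, 0 °C → rt
Reagents that add atoms: water, O
Why: Acid hydrolysis of the dioxolane, pulled forward by formation of the chelated β-diketone enol; C5 becomes sp2, which erases the cis fusion. Mild acid at or below room temperature is used so that the alkene does not move while C6 is still an ordinary ketone.

Step 8
Reactants: 14 exocyclic trione
Product: 15 8-methyl-8-ene-4,6,10-trione (C8=C9 conjugated with C10; C4/C6 enolised)
Conditions: DBU (2.2 equiv), CH2Cl2, 0 °C; cold dilute HCl wash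
Reagents that add atoms: none
Why: Base-mediated β,γ to α,β isomerisation of an unsaturated ketone. DBU first converts the C4/C6 β-diketone into its enolate, which switches C6 off as an acidifying group for C7–H. Only C9–H next to the free C10 ketone is then removed, and reprotonation at the exocyclic carbon gives the C8=C9 enone.

Step 9
Reactants: 15 enolised trione
Product: 16 6-triisopropylsilyloxy-5(6),8-diene-4,10-dione (vinylogous silyl ester, C4 carbonyl free)
Conditions: TIPSOTf (1.05 equiv), Et3N, CH2Cl2, −78 → 0 °C
Reagents that add atoms: triisopropylsilyl trifluoromethanesulfonate, CC(C)[Si](C(C)C)(C(C)C)OS(=O)(=O)C(F)(F)F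
Why: O-silylation of a β-diketone to a vinylogous silyl ester; the acidic β-diketone reacts before the C10 enone can be enolised. The two possible regioisomers can interconvert by 1,5-silyl shift. The isomer with C5=C6 (exocyclic to the five-membered ring, endocyclic in the seven-membered ring) and an intact cyclopentanone carbonyl at C4 should prevail.

Step 10
Reactants: 16 vinylogous silyl ester
Product: 17 (10R)-10α-hydroxy derivative of 16
Conditions: (S)-2-methyl-CBS-oxazaborolidine (0.5 equiv), BH3·SMe2, toluene/THF, −40 °C; MeOH
Reagents that add atoms: none
Why: Corey–Bakshi–Shibata reduction of an enone; C10 is the only ordinary ketone, because the C4 carbonyl is deactivated as a vinylogous ester. The catalyst reads quaternary C1 as the large flank and vinylic C9 as the small flank. It should therefore deliver hydride to the β face and set the 10α-alcohol against the substrate bias, which favours attack anti to the methyl group.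

Step 11
Reactants: 17 allylic alcohol; 18 isopropylmagnesium chloride
Product: 20 ketol (4β,10α-dihydroxy-4α-isopropyl-5α-H-dauc-8-en-6-one, trans-fused), via tertiary carbinol 19 (not isolated)
Conditions: 18/CeCl3 (4 equiv each), THF, −78 → −40 °C; pH 7 buffer; crude 19: TBAF, AcOH (1:1.2), THF, −20 → 0 °C
Reagents that add atoms: none
Why: 1,2-Addition of an organocerium reagent to a vinylogous ester (the first half of a Stork–Danheiser sequence; the C10 hydroxyl rides along as its alkoxide), then fluoride cleavage of the silyl enol ether. With C5 sp2 the only bias at C4 is the β methyl on C1, so isopropyl enters from the α face and gives the 4β-hydroxyl. Buffered fluoride instead of acid frees the C6 ketone without ionising the tertiary allylic carbinol, and C5 is protonated from the α face, anti to the methyl group, giving the trans fusion that is also the more stable one (C6 anti to isopropyl, hydroxyl hydrogen-bonded to the C6 carbonyl).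

Step 12
Reactants: 20 ketol
Product: 21 triol (dauc-8-ene-4β,6α,10α-triol)
Conditions: Me4NBH(OAc)3 (5 equiv), MeCN/AcOH (1:1), −30 °C
Reagents that add atoms: none
Why: Evans–Saksena reduction: the 4β-hydroxyl exchanges onto boron and hands hydride to C6 through a six-membered transition state from the β face, which sets the 6α-alcohol. The acidic, cold medium leaves the β,γ-alkene, the aldol unit and C5 untouched. Delivery from the more remote C10 hydroxyl would need a larger ring and should not compete.

Step 13
Reactants: 21 triol; 22 3,4-dimethoxybenzoyl chloride (veratroyl chloride)
Product: 23 6-O-veratroyl triol (4β,10α-dihydroxydauc-8-en-6α-yl 3,4-dimethoxybenzoate)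
Conditions: 22 (1.1 equiv), Et3N, DMAP (0.2 equiv), CH2Cl2, 0 °C → rt
Reagents that add atoms: none
Why: DMAP-catalysed acylation with one equivalent of acid chloride. The equatorial C6 hydroxyl should react ahead of the pseudoaxial C10 hydroxyl, which is neopentyl to quaternary C1, and the tertiary C4 hydroxyl is inert.

Step 14
Reactants: 23 alcohol; 24 angelic acid ((Z)-2-methylbut-2-enoic acid)
Product: 26 target, (1S,4R,5S,6S,10R)-10-angeloyloxy-4-hydroxydauc-8-en-6-yl 3,4-dimethoxybenzoate, via mixed anhydride 25 (not isolated)
Conditions: 24, 2,4,6-trichlorobenzoyl chloride, Et3N, toluene, rt; then 23, 80 °C (no DMAP)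
Reagents that add atoms: 2,4,6-trichlorobenzoyl chloride, O=C(Cl)c1c(Cl)cc(Cl)cc1Cl (its atoms enter only 25)
Why: Yamaguchi-type esterification through the mixed anhydride, run without a nucleophilic catalyst so that the (Z)-alkene of the angeloyl group is not isomerised by addition–elimination. Only one acylable hydroxyl is left and no ketone is present, so heating with amine base cannot trigger elimination.

## Compound list

1 | 3-methylcyclopent-2-en-1-one | CC1=CC(=O)CC1 | starting material
2 | vinylmagnesium bromide | C=C[Mg]Br | starting material
3 | acetaldehyde | CC=O | starting material
4 | bromomagnesium enolate (C4–O, C4=C5) of 3-methyl-3-vinylcyclopentanone | C=C[C@@]1(C)CCC(O[Mg]Br)=C1 | intermediate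
5 | (3R)-2-(1-hydroxyethyl)-3-methyl-3-vinylcyclopentan-1-one | C=C[C@@]1(C)CCC(=O)C1C(C)O | intermediate
6 | O-trimethylsilyl ether of hydroxy ketal 7 | C=C[C@@]1(C)CCC2(OCCO2)C1C(C)O[Si](C)(C)C | intermediate
7 | hydroxy ketal (C4 ethylene ketal of 5) | C=C[C@@]1(C)CCC2(OCCO2)C1C(C)O | intermediate
8 | methyl ketone (C5 acetyl, C4 ketal, C1 vinyl) | C=C[C@@]1(C)CCC2(OCCO2)C1C(C)=O | intermediate
9 | keto ester (C10 methyl ester, C5 acetyl, C4 ketal) | COC(=O)[C@@]1(C)CCC2(OCCO2)C1C(C)=O | intermediate
10 | cis-fused bicyclo[3.3.0]octane-2,4-dione with C1 methyl and C4 ethylene ketal | O=C1CC(=O)[C@H]2[C@]1(C)CCC23OCCO3 | intermediate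
11 | propa-1,2-diene (allene) | C=C=C | starting material
12 | methylenecyclobutanol (adduct of the C10 enol, allene on the β face) | O[C@]12CC(=C)[C@H]1C(=O)[C@H]3[C@]2(C)CCC34OCCO4 | intermediate
13 | cis-fused 8-methylene-6,10-dione with C4 ethylene ketal | O=C1CC(=C)CC(=O)[C@H]2[C@]1(C)CCC23OCCO3 | intermediate
14 | 8-methylene-4,6,10-trione (C6 enol drawn) | O=C1CC(=C)CC(O)=C2C(=O)CC[C@]12C | intermediate
15 | 8-methyl-8-ene-4,6,10-trione (C6 enol drawn) | O=C1C=C(C)CC(O)=C2C(=O)CC[C@]12C | intermediate
16 | 6-triisopropylsilyloxy-5(6),8-diene-4,10-dione | O=C1C=C(C)CC(O[Si](C(C)C)(C(C)C)C(C)C)=C2C(=O)CC[C@]12C | intermediate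
17 | 10α-hydroxy-6-triisopropylsilyloxy-5(6),8-dien-4-one | O[C@@H]1C=C(C)CC(O[Si](C(C)C)(C(C)C)C(C)C)=C2C(=O)CC[C@]12C | intermediate
18 | isopropylmagnesium chloride | CC(C)[Mg]Cl | starting material
19 | 4β,10α-dihydroxy-4α-isopropyl-6-triisopropylsilyloxy-5(6),8-diene | O[C@@H]1C=C(C)CC(O[Si](C(C)C)(C(C)C)C(C)C)=C2[C@](O)(C(C)C)CC[C@]12C | intermediate
20 | ketol, 4β,10α-dihydroxy-5α-H-dauc-8-en-6-one | O[C@@H]1C=C(C)CC(=O)[C@@H]2[C@]1(C)CC[C@@]2(O)C(C)C | intermediate
21 | dauc-8-ene-4β,6α,10α-triol | O[C@@H]1C=C(C)C[C@H](O)[C@@H]2[C@]1(C)CC[C@@]2(O)C(C)C | intermediate
22 | 3,4-dimethoxybenzoyl chloride | COc1ccc(cc1OC)C(=O)Cl | starting material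
23 | 4β,10α-dihydroxydauc-8-en-6α-yl 3,4-dimethoxybenzoate | O[C@@H]1C=C(C)C[C@H](OC(=O)c2ccc(OC)c(OC)c2)[C@@H]2[C@]1(C)CC[C@@]2(O)C(C)C | intermediate
24 | angelic acid | C/C=C(/C)C(=O)O | starting material
25 | angelic 2,4,6-trichlorobenzoic anhydride | C/C=C(/C)C(=O)OC(=O)c1c(Cl)cc(Cl)cc1Cl | intermediate
26 | target CNP0142353.1 | C/C=C(/C)C(=O)O[C@@H]1C=C(C)C[C@H](OC(=O)c2ccc(OC)c(OC)c2)[C@@H]2[C@]1(C)CC[C@@]2(O)C(C)C | target

## Step count and least certain steps

Total steps: 14. Longest linear sequence: 14 (steps 1–14; the route is linear, and 11, 18, 22 and 24 are bought).

**Step 6 (key step, proposed new method).**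
- What may go wrong: the orientation may reverse, with the central allene carbon bonding to the oxygen-bearing enol carbon. That would place the methylene next to a carbonyl instead of on C8.
- The cycloaddition may also be slow, because hydrogen-bonded enol aggregates lose their excitation by proton transfer.
- The product may be over-irradiated, since both of its ketones are β,γ-unsaturated and can undergo acyl shifts.
- Fallback (stepwise form built from known reactions): it sets out from 10, which is O-acetylated (Ac2O, Et3N) to enol acetate F1. The site of O-acylation has no consequence, because either enol ester ends in the same dione.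
- Irradiation of this ordinary β-acyloxy enone with 11 is a standard enone–allene photocycloaddition. It gives the isolable acetoxy methylenecyclobutane F2, which is taken out of the light.
- Brief treatment with K2CO3 in MeOH at 0 °C removes the acetyl group. The cyclobutanolate opens by retro-aldol cleavage, which comes back to the route at 13.

**Step 11.**
- What may go wrong: the tertiary carbinol, which is allylic to a silyl enol ether, may ionise during work-up, with loss of the C4 oxygen.
- Addition may occur at C6 if part of the silyl group sits on the C4 oxygen.
- The hindered carbonyl may be reduced or enolised by the secondary organometallic.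
- C5 may be protonated from the β face. This cannot be corrected by base, because the β,γ-alkene would move first.
- Fallback: accept the dehydration and put the oxygen back by directed epoxidation. It sets out from 17, which is silylated (TBSOTf, 2,6-lutidine) to bis-silyl compound F3.
- Addition of 18/CeCl3 followed by aqueous oxalic acid completes the Stork–Danheiser transposition to 4,8-dien-6-one F4.
- Luche reduction (NaBH4, CeCl3, MeOH), with hydride from the α face, gives 6β-allylic alcohol F5.
- VO(acac)2/tBuOOH delivers oxygen syn to that hydroxyl and gives 4β,5β-epoxy alcohol F6.
- Dess–Martin oxidation gives epoxy ketone F7.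
- SmI2 in THF/MeOH at −90 °C cleaves the C5–O bond to give ketol silyl ether F8.
- HF·pyridine removes the silyl group and comes back to the route at 20.

**Step 10.**
- What may go wrong: facial selectivity may be poor, because the catalyst must send hydride past the axial C1 methyl against the substrate preference.
- The Lewis-basic C4 carbonyl may also be reduced in competition.
- Fallback: use the substrate bias and bring the oxygen in from the open α face. It sets out from 16. Luche reduction gives 10β-alcohol F9.
- A Mitsunobu reaction with formic acid (PPh3, DIAD) inverts C10 to 10α-formate F10.
- KHCO3 in MeOH at 0 °C cleaves the formate and comes back to the route at 17.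

**Step 8.**
- What may go wrong: control over the direction of alkene migration may be lost if migration starts before the β-diketone is fully deprotonated.
- Long exposure to base may also equilibrate the alkene toward conjugation with the C4–C6 system.
- Fallback: mask C6 covalently before the alkene is moved. It sets out from 14, which is silylated (TIPSOTf, Et3N) to exocyclic vinylogous silyl ester F11.
- In F11, C10 is the only ketone, so catalytic DBU can move the alkene only toward C10. This comes back to the route at 16.

**Step 13.**
- What may go wrong: site selectivity between the two hindered secondary hydroxyls may be insufficient, leading to acylation at C10 or at both positions.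
- Fallback: protect C10 at the stage where it is the only secondary hydroxyl. It sets out from 20, which is silylated (TESCl, imidazole, 0 °C) to ketol triethylsilyl ether F12.
- The reduction of step 12 gives diol F13, and 22 with DMAP gives veratrate F14.
- HF·pyridine removes the silyl group and comes back to the route at 23.

**Step 1.**
- What may go wrong: the catalyst may discriminate the enone faces poorly with a small sp2 Grignard reagent on a five-membered enone.
- Some 1,2-addition may compete.
- Fallback: upgrade the enantiomeric purity by classical resolution at the one acidic intermediate. It sets out from 10, a vinylogous acid. This is crystallised as its diastereomeric salt with 1-phenylethylamine (enantiomer chosen to bring down the drawn configuration of 10), ammonium enolate F15.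
- Cold dilute acid releases the enriched dione and comes back to the route at 10.

## Further compounds

F1 | step 6 | enol acetate of 10 (C6–O-acetyl isomer drawn) | O=C1C=C(OC(C)=O)[C@H]2[C@]1(C)CCC23OCCO3
F2 | step 6 | acetoxy methylenecyclobutane (head-to-head allene adduct of F1, β face) | O=C1[C@H]2C(=C)C[C@@]2(OC(C)=O)[C@H]3[C@]1(C)CCC34OCCO4
F3 | step 11 | 10α-tert-butyldimethylsilyl ether of 17 | CC(C)(C)[Si](C)(C)O[C@@H]1C=C(C)CC(O[Si](C(C)C)(C(C)C)C(C)C)=C2C(=O)CC[C@]12C
F4 | step 11 | 10α-tert-butyldimethylsilyloxydauca-4,8-dien-6-one | CC(C)(C)[Si](C)(C)O[C@@H]1C=C(C)CC(=O)C2=C(C(C)C)CC[C@]12C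
F5 | step 11 | 10α-silyloxydauca-4,8-dien-6β-ol | CC(C)(C)[Si](C)(C)O[C@@H]1C=C(C)C[C@@H](O)C2=C(C(C)C)CC[C@]12C
F6 | step 11 | 4β,5β-epoxy-10α-silyloxydauc-8-en-6β-ol | CC(C)(C)[Si](C)(C)O[C@@H]1C=C(C)C[C@@H](O)[C@@]23O[C@@]3(C(C)C)CC[C@]12C
F7 | step 11 | 4β,5β-epoxy-10α-silyloxydauc-8-en-6-one | CC(C)(C)[Si](C)(C)O[C@@H]1C=C(C)CC(=O)[C@@]23O[C@@]3(C(C)C)CC[C@]12C
F8 | step 11 | 10-O-tert-butyldimethylsilyl ether of ketol 20 | CC(C)(C)[Si](C)(C)O[C@@H]1C=C(C)CC(=O)[C@@H]2[C@]1(C)CC[C@@]2(O)C(C)C
F9 | step 10 | 10β-epimer of 17 | O[C@H]1C=C(C)CC(O[Si](C(C)C)(C(C)C)C(C)C)=C2C(=O)CC[C@]12C
F10 | step 10 | 10α-formate of 17 | O=CO[C@@H]1C=C(C)CC(O[Si](C(C)C)(C(C)C)C(C)C)=C2C(=O)CC[C@]12C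
F11 | step 8 | 8-methylene-6-triisopropylsilyloxy-5(6)-ene-4,10-dione | O=C1CC(=C)CC(O[Si](C(C)C)(C(C)C)C(C)C)=C2C(=O)CC[C@]12C
F12 | step 13 | 10-O-triethylsilyl ether of ketol 20 | CC[Si](CC)(CC)O[C@@H]1C=C(C)CC(=O)[C@@H]2[C@]1(C)CC[C@@]2(O)C(C)C
F13 | step 13 | 10-O-triethylsilyl ether of triol 21 | CC[Si](CC)(CC)O[C@@H]1C=C(C)C[C@H](O)[C@@H]2[C@]1(C)CC[C@@]2(O)C(C)C
F14 | step 13 | 10-O-triethylsilyl ether of veratrate 23 | CC[Si](CC)(CC)O[C@@H]1C=C(C)C[C@H](OC(=O)c2ccc(OC)c(OC)c2)[C@@H]2[C@]1(C)CC[C@@]2(O)C(C)C
F15 | step 1 | 1-phenylethylammonium enolate of 10 (hand of the amine not drawn) | CC([NH3+])c1ccccc1.[O-]C1=CC(=O)[C@H]2[C@]1(C)CCC23OCCO3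
A1 | alternative 1 | seven-membered lactone with ring oxygen on C8 (C1, C8 and enol-ether geometry left open) | CC1C(=O)OC(C)(C=COCc2ccc(OC)cc2)C[C@H](O[Si](C)(C)C(C)(C)C)[C@H]1C1(C(C)C)OCCO1
A2 | alternative 1 | cycloheptene carboxylic acid with quaternary C1 and C10 ether | OC(=O)[C@]1(C)[C@H](OCc2ccc(OC)cc2)C=C(C)C[C@H](O[Si](C)(C)C(C)(C)C)[C@H]1C1(C(C)C)OCCO1
A3 | alternative 2 | acyclic tertiary α-chloro methyl ketone with tethered 2-silyloxydiene (C1 and alkene geometries left open) | CC(=O)C(C)(Cl)CC[C@@](O[Si](C)(C)C)(C(C)C)C=C(O[Si](CC)(CC)CC)C=CC
A4 | alternative 2 | bicyclic C10 ketone with C6 enol silyl ether | O=C1C[C@H](C)C=C(O[Si](CC)(CC)CC)[C@@H]2[C@]1(C)CC[C@@]2(O[Si](C)(C)C)C(C)C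
A5 | alternative 3 | 3-methylcyclopent-2-en-1-one (identical with 1) | CC1=CC(=O)CC1
A6 | alternative 3 | 4-methyl-1,2-bis(trimethylsilyloxy)cyclopent-1-ene | CC1CC(O[Si](C)(C)C)=C(O[Si](C)(C)C)C1
A7 | alternative 3 | cis-anti-cis 5-4-5 photoadduct (one enantiomer drawn) | C[C@]12CCC(=O)[C@H]1[C@]1(O[Si](C)(C)C)C[C@H](C)C[C@]21O[Si](C)(C)C
A8 | alternative 3 | saturated cis-fused 8-methyl-4,6,10-trione (C8 left open) | O=C1CC(C)CC(=O)[C@H]2[C@]1(C)CCC2=O
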